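**Plan**

- Retrosynthesis: the two silyl ethers and the MOM ether come off last. Ring C is then cut at C3–C4, where the C3 carbinol and the C4 aryl ketone form a benzoin retron, which opens the dihydroflavonol to a dialdehyde.
- The dialdehyde is cut at the O1–C2 aryl ether bond (ring A phenol plus a 4-hydroxymandelate carrying ring B) and at the 7-O–CH2 bond (2,4,6-trihydroxybenzaldehyde plus an allylic alcohol from prenyl acetate).
- Forward: the side chain is made and joined to the 4-hydroxyl of ring A, one ortho hydroxyl is capped as MOM ether, and the other is etherified with the mandelate. Both carbonyl groups are reduced and reoxidised to the dialdehyde, and ring C closes last; rings A and B are bought.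
- Enabling feature: in the open form C2 is benzylic, oxygen-substituted and alpha to the C3 aldehyde, so it racemises freely, while the ring A formyl carbon (future C4) can act as acyl anion equivalent towards C3.
- Stereochemistry: C2 comes from a chiral triazolylidene carbene in a dynamic kinetic resolution during ring closure, C3 from equilibration to the trans diequatorial ketol, and the E alkene from the SeO2 allylic oxidation.

Key step: step 11

Assumption: 4-hydroxymandelic acid is used as the racemate, and the (5aR,10bS) antipode of the triazolium salt is taken as the one leading to the 2R series; if the sense of induction is the opposite, the equally available (5aS,10bR) antipode is used with nothing else changed.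

Abbreviations: TBS = tert-butyldimethylsilyl; MOM = methoxymethyl; DIAD = diisopropyl azodicarboxylate.

**Route**

Step 1
Reactants: 1 prenyl acetate (3-methylbut-2-en-1-yl acetate)
Product: 2 (E)-4-hydroxy-3-methylbut-2-en-1-yl acetate
Conditions: SeO2 (0.3 equiv), t-BuOOH (3 equiv), salicylic acid (0.1 equiv), CH2Cl2, rt
Reagents that add atoms: SeO2 (selenium dioxide) O=[Se]=O, which delivers the oxygen; tert-butyl hydroperoxide CC(C)(C)OO, which restores it
Why: Riley allylic oxidation (ene reaction of SeO2, then 2,3-sigmatropic shift) hydroxylates the methyl group trans to the acetoxymethyl chain, which fixes the E geometry, while t-BuOOH recycles the selenium and limits over-oxidation.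

Step 2
Reactants: 2 (E)-4-hydroxy-3-methylbut-2-en-1-yl acetate
Product: 3 (E)-4-(TBS-oxy)-3-methylbut-2-en-1-yl acetate
Conditions: TBSCl, imidazole, CH2Cl2, 0 °C to rt
Reagents that add atoms: tert-butyldimethylsilyl chloride CC(C)(C)[Si](C)(C)Cl
Why: Silylation of a primary alcohol with a silyl chloride and imidazole is routine and leaves the acetate and the alkene untouched.

Step 3
Reactants: 3 (E)-4-(TBS-oxy)-3-methylbut-2-en-1-yl acetate
Product: 4 (E)-4-(TBS-oxy)-3-methylbut-2-en-1-ol
Conditions: K2CO3 (0.2 equiv), MeOH, 0 °C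
Reagents that add atoms: none
Why: Base-catalysed transesterification with methanol removes the acetate, the primary silyl ether and the alkene geometry being stable to these conditions.

Step 4
Reactants: 5 rac-4-hydroxymandelic acid
Product: 6 methyl rac-4-hydroxymandelate
Conditions: H2SO4 (cat.), MeOH, rt
Reagents that add atoms: methanol CO
Why: Fischer esterification at room temperature, in which the benzylic hydroxyl is not etherified because the adjacent carboxyl group disfavours its ionisation.

Step 5
Reactants: 6 methyl rac-4-hydroxymandelate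
Product: 7 methyl rac-2-hydroxy-2-[4-(TBS-oxy)phenyl]acetate
Conditions: TBSCl (1.05 equiv), imidazole, DMF, 0 °C
Reagents that add atoms: tert-butyldimethylsilyl chloride CC(C)(C)[Si](C)(C)Cl
Why: Chemoselective silylation, the acidic and unhindered phenol reacting with TBSCl and imidazole well before the hindered secondary alpha-hydroxy ester.

Step 6
Reactants: 8 2,4,6-trihydroxybenzaldehyde; 4 (E)-4-(TBS-oxy)-3-methylbut-2-en-1-ol
Product: 9 2,6-dihydroxy-4-{[(E)-4-(TBS-oxy)-3-methylbut-2-en-1-yl]oxy}benzaldehyde
Conditions: PPh3, DIAD, THF, 0 °C to rt (8 in slight excess)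
Reagents that add atoms: none
Why: Mitsunobu etherification in which the 4-hydroxyl, the most acidic and the only one not hydrogen-bonded to the formyl group, is alkylated selectively by the primary allylic alcohol in an SN2 step that keeps the E alkene.

Step 7
Reactants: 9 2,6-dihydroxy-4-{[(E)-4-(TBS-oxy)-3-methylbut-2-en-1-yl]oxy}benzaldehyde
Product: 10 2-hydroxy-6-(methoxymethoxy)-4-{[(E)-4-(TBS-oxy)-3-methylbut-2-en-1-yl]oxy}benzaldehyde
Conditions: MOMCl (1.1 equiv), i-Pr2NEt, CH2Cl2, 0 °C
Reagents that add atoms: chloromethyl methyl ether COCCl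
Why: Mono-alkylation with MOMCl and a hindered amine stops after one of the two equivalent ortho hydroxyls, because the remaining one is locked in a strong hydrogen bond to the formyl group and does not react under these mild conditions.

Step 8
Reactants: 10 2-hydroxy-6-(methoxymethoxy)-4-{[(E)-4-(TBS-oxy)-3-methylbut-2-en-1-yl]oxy}benzaldehyde; 7 methyl rac-2-hydroxy-2-[4-(TBS-oxy)phenyl]acetate
Product: 11 methyl rac-2-[2-formyl-3-(methoxymethoxy)-5-{[(E)-4-(TBS-oxy)-3-methylbut-2-en-1-yl]oxy}phenoxy]-2-[4-(TBS-oxy)phenyl]acetate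
Conditions: PPh3, DIAD, THF, 0 °C to rt
Reagents that add atoms: none
Why: Mitsunobu etherification of the acidic chelated phenol with the secondary benzylic alcohol of the mandelate forms the O1–C2 bond as a racemate, which is what the later resolution needs, so stereochemical leakage at this carbon is of no concern.

Step 9
Reactants: 11 methyl rac-2-[2-formyl-3-(methoxymethoxy)-5-{[(E)-4-(TBS-oxy)-3-methylbut-2-en-1-yl]oxy}phenoxy]-2-[4-(TBS-oxy)phenyl]acetate
Product: 12 rac-2-[2-(hydroxymethyl)-3-(methoxymethoxy)-5-{[(E)-4-(TBS-oxy)-3-methylbut-2-en-1-yl]oxy}phenoxy]-2-[4-(TBS-oxy)phenyl]ethanol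
Conditions: i-Bu2AlH (5 equiv), CH2Cl2, −78 to 0 °C; aq. KNaC4H4O6 (potassium sodium tartrate) work-up
Reagents that add atoms: none
Why: Hydride reduction of the aryl aldehyde and the methyl ester with excess i-Bu2AlH at low temperature brings both carbons to the alcohol level under conditions that spare the MOM ether and the alkyl and aryl silyl ethers.

Step 10
Reactants: 12 rac-2-[2-(hydroxymethyl)-3-(methoxymethoxy)-5-{[(E)-4-(TBS-oxy)-3-methylbut-2-en-1-yl]oxy}phenoxy]-2-[4-(TBS-oxy)phenyl]ethanol
Product: 13 rac-2-[2-formyl-3-(methoxymethoxy)-5-{[(E)-4-(TBS-oxy)-3-methylbut-2-en-1-yl]oxy}phenoxy]-2-[4-(TBS-oxy)phenyl]acetaldehyde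
Conditions: Dess–Martin periodinane (2.6 equiv), pyridine, CH2Cl2, 0 °C to rt; quick filtration, used at once
Reagents that add atoms: none
Why: Dess–Martin oxidation of the benzylic and the primary alcohol, buffered with pyridine so that neither the acid-labile trioxygenated benzylic alcohol nor the enolisable alpha-aryloxy aldehyde is exposed to free acid.

Step 11
Reactants: 13 rac-2-[2-formyl-3-(methoxymethoxy)-5-{[(E)-4-(TBS-oxy)-3-methylbut-2-en-1-yl]oxy}phenoxy]-2-[4-(TBS-oxy)phenyl]acetaldehyde
Product: 14 (2R,3R)-3-hydroxy-5-(methoxymethoxy)-2-[4-(TBS-oxy)phenyl]-7-{[(E)-4-(TBS-oxy)-3-methylbut-2-en-1-yl]oxy}chroman-4-one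
Conditions: (5aR,10bS)-2-(pentafluorophenyl)-5a,10b-dihydro-4H,6H-indeno[2,1-b][1,2,4]triazolo[4,3-d][1,4]oxazin-2-ium tetrafluoroborate (15 mol %), i-Pr2NEt (1.0 equiv), 4 Å molecular sieves, degassed toluene (0.02 M), 0 °C to rt, Ar
Reagents that add atoms: none
Why: Proposed new method: the triazolylidene freed by the amine adds to the ring A formyl group of 13, proton transfer gives the aminoenol (acyl anion equivalent), this attacks the aliphatic aldehyde to form C3–C4, and the resulting alkoxide expels the carbene to leave the C4 aryl ketone; the closest known reactions are the carbene-catalysed intramolecular crossed aldehyde–ketone benzoin cyclisation to 3-hydroxychroman-4-ones and carbene-catalysed dynamic kinetic crossed benzoin additions to configurationally labile alpha-keto esters, neither of which joins two aldehydes while resolving the alpha-carbon. Ring C closes in a 6-exo-trig mode through a chair-like arrangement in which the aminoenol hydroxyl hydrogen-bonds to the acceptor oxygen. C2 is set by the catalyst: the alpha-aryl-alpha-aryloxy aldehyde racemises through its conjugated enol under i-Pr2NEt faster than it cyclises, and the indane wall of the catalyst should let only the enantiomer react that places the 4-silyloxyphenyl group equatorial on the open face, giving 2R. C3 is formed in the same bond formation and, lying alpha to the new ketone, is corrected by enediol equilibration to the trans diequatorial 3R arrangement dictated by C2. The step needs the ring A aldehyde to be the donor and ring closure to be slower than racemisation: the aliphatic formyl group sits on a tertiary carbon between an aryl and an aryloxy group and is partly parked as its enol, which retards aminoenol formation there (the path that would expel the ring A phenoxide), whereas the small MOM ether, chosen over a silyl ether because it cannot migrate to the carbinolate of the carbene adduct, keeps the doubly ortho-substituted ring A formyl group accessible, and the electron-poor N-C6F5 triazolium makes that adduct acidic enough to turn over with a weak base.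

Step 12
Reactants: 14 (2R,3R)-3-hydroxy-5-(methoxymethoxy)-2-[4-(TBS-oxy)phenyl]-7-{[(E)-4-(TBS-oxy)-3-methylbut-2-en-1-yl]oxy}chroman-4-one
Product: 15 (2R,3R)-3-hydroxy-2-(4-hydroxyphenyl)-7-{[(E)-4-hydroxy-3-methylbut-2-en-1-yl]oxy}-5-(methoxymethoxy)chroman-4-one
Conditions: HF·pyridine, pyridine, THF, 0 °C to rt
Reagents that add atoms: none
Why: Fluoride-mediated desilylation with pyridine-buffered HF·pyridine cleaves the aryl and the primary silyl ether without base, so the base-sensitive 3-hydroxychroman-4-one and its two stereocentres are not disturbed and the acetal stays in place.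

Step 13
Reactants: 15 (2R,3R)-3-hydroxy-2-(4-hydroxyphenyl)-7-{[(E)-4-hydroxy-3-methylbut-2-en-1-yl]oxy}-5-(methoxymethoxy)chroman-4-one
Product: 16 (2R,3R)-3,5-dihydroxy-2-(4-hydroxyphenyl)-7-{[(E)-4-hydroxy-3-methylbut-2-en-1-yl]oxy}chroman-4-one (target)
Conditions: HCl (0.5 M in MeOH), 0 °C to rt
Reagents that add atoms: none
Why: Acid-catalysed acetal exchange with methanol, in which the MOM ether peri to the C4 carbonyl is unusually labile because the released phenol is chelated, so dilute acid at or below room temperature should suffice and spare the allylic ether, the allylic alcohol and both stereocentres.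

**Compound list**

1 | prenyl acetate | CC(C)=CCOC(C)=O | starting material
2 | (E)-4-hydroxy-3-methylbut-2-en-1-yl acetate | C/C(=C\COC(C)=O)CO | intermediate
3 | (E)-4-(TBS-oxy)-3-methylbut-2-en-1-yl acetate | C/C(=C\COC(C)=O)CO[Si](C)(C)C(C)(C)C | intermediate
4 | (E)-4-(TBS-oxy)-3-methylbut-2-en-1-ol | C/C(=C\CO)CO[Si](C)(C)C(C)(C)C | intermediate
5 | rac-4-hydroxymandelic acid | OC(C(=O)O)c1ccc(O)cc1 | starting material
6 | methyl rac-4-hydroxymandelate | COC(=O)C(O)c1ccc(O)cc1 | intermediate
7 | methyl rac-2-hydroxy-2-[4-(TBS-oxy)phenyl]acetate | COC(=O)C(O)c1ccc(O[Si](C)(C)C(C)(C)C)cc1 | intermediate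
8 | 2,4,6-trihydroxybenzaldehyde | O=Cc1c(O)cc(O)cc1O | starting material
9 | 2,6-dihydroxy-4-{[(E)-4-(TBS-oxy)-3-methylbut-2-en-1-yl]oxy}benzaldehyde | C/C(=C\COc1cc(O)c(C=O)c(O)c1)CO[Si](C)(C)C(C)(C)C | intermediate
10 | 2-hydroxy-6-(methoxymethoxy)-4-{[(E)-4-(TBS-oxy)-3-methylbut-2-en-1-yl]oxy}benzaldehyde | C/C(=C\COc1cc(O)c(C=O)c(OCOC)c1)CO[Si](C)(C)C(C)(C)C | intermediate
11 | methyl rac-2-[2-formyl-3-(methoxymethoxy)-5-{[(E)-4-(TBS-oxy)-3-methylbut-2-en-1-yl]oxy}phenoxy]-2-[4-(TBS-oxy)phenyl]acetate | C/C(=C\COc1cc(OCOC)c(C=O)c(c1)OC(C(=O)OC)c1ccc(O[Si](C)(C)C(C)(C)C)cc1)CO[Si](C)(C)C(C)(C)C | intermediate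
12 | rac-2-[2-(hydroxymethyl)-3-(methoxymethoxy)-5-{[(E)-4-(TBS-oxy)-3-methylbut-2-en-1-yl]oxy}phenoxy]-2-[4-(TBS-oxy)phenyl]ethanol | C/C(=C\COc1cc(OCOC)c(CO)c(c1)OC(CO)c1ccc(O[Si](C)(C)C(C)(C)C)cc1)CO[Si](C)(C)C(C)(C)C | intermediate
13 | rac-2-[2-formyl-3-(methoxymethoxy)-5-{[(E)-4-(TBS-oxy)-3-methylbut-2-en-1-yl]oxy}phenoxy]-2-[4-(TBS-oxy)phenyl]acetaldehyde | C/C(=C\COc1cc(OCOC)c(C=O)c(c1)OC(C=O)c1ccc(O[Si](C)(C)C(C)(C)C)cc1)CO[Si](C)(C)C(C)(C)C | intermediate
14 | (2R,3R)-3-hydroxy-5-(methoxymethoxy)-2-[4-(TBS-oxy)phenyl]-7-{[(E)-4-(TBS-oxy)-3-methylbut-2-en-1-yl]oxy}chroman-4-one | C/C(=C\COc1cc(OCOC)c2c(c1)O[C@H](c1ccc(O[Si](C)(C)C(C)(C)C)cc1)[C@@H](O)C2=O)CO[Si](C)(C)C(C)(C)C | intermediate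
15 | (2R,3R)-3-hydroxy-2-(4-hydroxyphenyl)-7-{[(E)-4-hydroxy-3-methylbut-2-en-1-yl]oxy}-5-(methoxymethoxy)chroman-4-one | C/C(=C\COc1cc(OCOC)c2c(c1)O[C@H](c1ccc(O)cc1)[C@@H](O)C2=O)CO | intermediate
16 | (2R,3R)-3,5-dihydroxy-2-(4-hydroxyphenyl)-7-{[(E)-4-hydroxy-3-methylbut-2-en-1-yl]oxy}chroman-4-one | C/C(=C\COc1cc(O)c2c(c1)O[C@H](c1ccc(O)cc1)[C@@H](O)C2=O)CO | target

Total step count: 13. Longest linear sequence: 11 steps (steps 1–3 and 6–13, from prenyl acetate).

**Steps most likely to fail**

Step 11 (the proposed new method). The carbene may engage the aliphatic formyl group first and expel the ring A phenoxide by internal redox. Aminoenol formation at the doubly ortho-substituted ring A formyl group may also be too slow, or ring closure may outrun racemisation so that enantio- and diastereocontrol are lost. The fallback uses known chemistry (chalcone epoxide route), sets out from alcohol 4 and rejoins the route at target 16. Mitsunobu coupling of 4 with commercial 2,4,6-trihydroxyacetophenone should give 1-(2,6-dihydroxy-4-{[(E)-4-(TBS-oxy)-3-methylbut-2-en-1-yl]oxy}phenyl)ethanone F1. NaH and MOMCl in DMF then give 1-(2,6-bis(methoxymethoxy)-4-{[(E)-4-(TBS-oxy)-3-methylbut-2-en-1-yl]oxy}phenyl)ethanone F2. Claisen–Schmidt condensation with commercial 4-(methoxymethoxy)benzaldehyde (KOH, EtOH, rt) gives the (E)-chalcone F3. Juliá–Colonna epoxidation (poly-L-leucine, urea–H2O2, DBU, THF) should give the (2R,3S)-epoxy ketone F4. Warm methanolic HCl finally removes the three MOM groups and the silyl ether while a freed ortho phenol opens the epoxide at the benzylic carbon with inversion (6-endo), which should deliver 16 directly in the 2R,3R series.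

Step 10. The electron-rich benzylic alcohol may ionise under the acetic acid released by the oxidant before it is oxidised, and the enolisable dialdehyde may be lost by aldol or autoxidation during isolation. The fallback sets out from diol 12 and returns at 13, dividing the oxidation into two chemoselective, non-acidic operations. MnO2 in CH2Cl2 oxidises only the benzylic alcohol to rac-2-{2-hydroxy-1-[4-(TBS-oxy)phenyl]ethoxy}-6-(methoxymethoxy)-4-{[(E)-4-(TBS-oxy)-3-methylbut-2-en-1-yl]oxy}benzaldehyde F5, which can be purified and stored. The remaining primary alcohol is then oxidised by the Parikh–Doering method (SO3·pyridine, DMSO, i-Pr2NEt, 0 °C) immediately before step 11 to give 13.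

Step 8. Attack of the chelated phenol may be sluggish, so that the para-silyloxybenzylic oxyphosphonium ion ionises and is captured by the hydrazide instead. The fallback sets out from 7 and 10 and returns at 11, replacing redox condensation by a Williamson ether synthesis. Appel bromination of 7 (CBr4, PPh3, CH2Cl2, 0 °C) gives methyl rac-2-bromo-2-[4-(TBS-oxy)phenyl]acetate F6, which alkylates the phenoxide of 10 (K2CO3, acetone, rt) to give 11.

**Further compounds**

F1 | step 11 | 1-(2,6-dihydroxy-4-{[(E)-4-(TBS-oxy)-3-methylbut-2-en-1-yl]oxy}phenyl)ethanone | C/C(=C\COc1cc(O)c(C(C)=O)c(O)c1)CO[Si](C)(C)C(C)(C)C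
F2 | step 11 | 1-(2,6-bis(methoxymethoxy)-4-{[(E)-4-(TBS-oxy)-3-methylbut-2-en-1-yl]oxy}phenyl)ethanone | C/C(=C\COc1cc(OCOC)c(C(C)=O)c(OCOC)c1)CO[Si](C)(C)C(C)(C)C
F3 | step 11 | (E)-1-(2,6-bis(methoxymethoxy)-4-{[(E)-4-(TBS-oxy)-3-methylbut-2-en-1-yl]oxy}phenyl)-3-[4-(methoxymethoxy)phenyl]prop-2-en-1-one | C/C(=C\COc1cc(OCOC)c(C(=O)/C=C/c2ccc(OCOC)cc2)c(OCOC)c1)CO[Si](C)(C)C(C)(C)C
F4 | step 11 | (2,6-bis(methoxymethoxy)-4-{[(E)-4-(TBS-oxy)-3-methylbut-2-en-1-yl]oxy}phenyl){(2R,3S)-3-[4-(methoxymethoxy)phenyl]oxiran-2-yl}methanone | C/C(=C\COc1cc(OCOC)c(C(=O)[C@@H]2O[C@H]2c3ccc(OCOC)cc3)c(OCOC)c1)CO[Si](C)(C)C(C)(C)C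
F5 | step 10 | rac-2-{2-hydroxy-1-[4-(TBS-oxy)phenyl]ethoxy}-6-(methoxymethoxy)-4-{[(E)-4-(TBS-oxy)-3-methylbut-2-en-1-yl]oxy}benzaldehyde | C/C(=C\COc1cc(OCOC)c(C=O)c(c1)OC(CO)c1ccc(O[Si](C)(C)C(C)(C)C)cc1)CO[Si](C)(C)C(C)(C)C
F6 | step 8 | methyl rac-2-bromo-2-[4-(TBS-oxy)phenyl]acetate | COC(=O)C(Br)c1ccc(O[Si](C)(C)C(C)(C)C)cc1
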